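**Retrosynthetic overview**
1. Guaiane numbering is used: cyclopentane C1–C5 (C4 quaternary), cycloheptene C1, C5–C10 (C5=C6; C7 bears C11(CH3)2OH; C10 bears CH3). The arene is finished last: two ring acylations by directed lithiation of a 2,4,6-trimethoxybenzyl group, then O-demethylation.
2. C7–H and C11–OH come from a C5=C6–C7=C11 diene (epoxidation, then Pd/formate hydrogenolysis with inversion). The diene comes from a C5=C6–C7=O enone (Wittig), the enone from a C6=C7 silyl enol ether (Saegusa–Ito), and the C10 methyl from an exocyclic methylene.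
3. Key disconnection: the seven-membered ring shares only the C1–C5 bond with the five-membered ring. Cutting C1–C5 and C8–C9 leaves a four-carbon diene C5=C6–C7(OSi)=C8 and a three-carbon 2-(silylmethyl)allyl cation C9–C10–C1 (central carbon C10 is the methyl-bearing carbon), already linked by the tether C2–C3–C4. One intramolecular (4+3) cycloaddition closes the five- and the seven-membered ring together.
4. The acyclic precursor is built from (R)-2-methyl-2-(arylmethyl)pent-4-enal. Its quaternary carbon C4, the only stereocentre before the key step, comes from a catalytic asymmetric α-allylation of a Heck-derived aldehyde.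

Key step: step 8

Remark: Ar = 2,4,6-trimethoxyphenyl; β is the face of the cyclopentane that carries CH2Ar on C4, α the face of the C4 methyl group.

**Step 1**
Reactants: 1 2-iodo-1,3,5-trimethoxybenzene; 2 2-methylprop-2-en-1-ol
Product: 3 rac-2-methyl-3-(2,4,6-trimethoxyphenyl)propanal
Conditions: Pd(OAc)2 (5 mol%), n-Bu4NCl, NaHCO3, DMF, 50 °C
Reagents that add atoms: none
Why: Heck arylation of an allylic alcohol, in which carbopalladation of the 1,1-disubstituted alkene, β-hydride elimination toward the carbinol carbon and tautomerization should give the saturated aldehyde directly; the α-stereocentre forms as a racemate and is erased in step 2.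

**Step 2**
Reactants: 3 rac-2-methyl-3-(2,4,6-trimethoxyphenyl)propanal; 4 prop-2-en-1-ol
Product: 5 (R)-2-methyl-2-[(2,4,6-trimethoxyphenyl)methyl]pent-4-enal
Conditions: Pd(PPh3)4 (3 mol%), chiral phosphoric acid TRIP [3,3′-bis(2,4,6-triisopropylphenyl)-1,1′-binaphthyl-2,2′-diyl hydrogen phosphate, the enantiomer that gives (R)-5] (3 mol%), Ph2CHNH2 (40 mol%), 5 Å MS, toluene, 40 °C
Reagents that add atoms: none
Why: Direct asymmetric α-allylation of an α-branched aldehyde (Tsuji–Trost allylation under combined enamine and chiral-counteranion catalysis), in which the benzhydryl enamine of 3 should attack the π-allyl-palladium cation on the face selected by its chiral phosphate counterion, setting the (R)-quaternary carbon that becomes C4.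

**Step 3**
Reactants: 5 (R)-2-methyl-2-[(2,4,6-trimethoxyphenyl)methyl]pent-4-enal; 6 dimethyl (2-oxopropyl)phosphonate
Product: 7 (R,E)-5-methyl-5-[(2,4,6-trimethoxyphenyl)methyl]octa-3,7-dien-2-one
Conditions: K2CO3, THF/H2O, 40 °C
Reagents that add atoms: none
Why: Horner–Wadsworth–Emmons olefination of the non-enolizable aldehyde with a β-ketophosphonate should give the (E)-enone without touching the quaternary stereocentre.

**Step 4**
Reactants: 7 (R,E)-5-methyl-5-[(2,4,6-trimethoxyphenyl)methyl]octa-3,7-dien-2-one
Product: 8 tert-butyl(dimethyl){[(3E,5R)-5-methyl-5-[(2,4,6-trimethoxyphenyl)methyl]octa-1,3,7-trien-2-yl]oxy}silane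
Conditions: TBSOTf, Et3N, CH2Cl2, 0 °C
Reagents that add atoms: tert-butyldimethylsilyl trifluoromethanesulfonate, CC(C)(C)[Si](C)(C)OS(=O)(=O)C(F)(F)F
Why: Soft enolization and O-silylation of the methyl ketone (its only enolizable position) should give the 2-silyloxy-1,3-diene with the E geometry of the C5=C6 bond retained.

**Step 5**
Reactants: 8 tert-butyl(dimethyl){[(3E,5R)-5-methyl-5-[(2,4,6-trimethoxyphenyl)methyl]octa-1,3,7-trien-2-yl]oxy}silane
Product: 10 (4R,5E)-7-(tert-butyldimethylsilyloxy)-4-methyl-4-[(2,4,6-trimethoxyphenyl)methyl]octa-5,7-dien-1-ol, via pinacol boronate 9 (not isolated)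
Conditions: HBpin, [Ir(cod)Cl]2 (1.5 mol%), dppm (3 mol%), CH2Cl2, rt; then 30% H2O2, aq. NaOH, THF, 0 °C
Reagents that add atoms: pinacolborane, [H]B1OC(C)(C)C(C)(C)O1 (boron of 9 only); hydrogen peroxide, OO (oxygen of 10)
Why: Iridium-catalysed anti-Markovnikov hydroboration with pinacolborane should select the monosubstituted terminal alkene over the conjugated 1,1-disubstituted silyl dienol ether, and alkaline peroxide oxidation of the boronate gives the primary alcohol with C4 untouched.

**Step 6**
Reactants: 10 (4R,5E)-7-(tert-butyldimethylsilyloxy)-4-methyl-4-[(2,4,6-trimethoxyphenyl)methyl]octa-5,7-dien-1-ol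
Product: 11 (4R,5E)-7-(tert-butyldimethylsilyloxy)-4-methyl-4-[(2,4,6-trimethoxyphenyl)methyl]octa-5,7-dienal
Conditions: DMP (1,1,1-triacetoxy-1,1-dihydro-1,2-benziodoxol-3(1H)-one), pyridine, CH2Cl2, 0 °C to rt
Reagents that add atoms: none
Why: Periodinane oxidation buffered with pyridine should convert the primary alcohol into the aldehyde without acid that would cleave the silyl dienol ether.

**Step 7**
Reactants: 11 (4R,5E)-7-(tert-butyldimethylsilyloxy)-4-methyl-4-[(2,4,6-trimethoxyphenyl)methyl]octa-5,7-dienal; 12 (2-bromoallyl)trimethylsilane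
Product: 13 (6R,7E)-9-(tert-butyldimethylsilyloxy)-6-methyl-2-methylidene-1-(trimethylsilyl)-6-[(2,4,6-trimethoxyphenyl)methyl]deca-7,9-dien-3-ol (both C3 epimers)
Conditions: 12, Mg, THF, rt; then 11, THF, −78 to 0 °C; aq. NH4Cl
Reagents that add atoms: none
Why: Grignard addition of the 2-metallated allylsilane to the aldehyde should give the secondary allylic alcohol while the silyl dienol ether stays inert; the carbinol carbon (C1 of the target) forms as an epimer mixture, which is irrelevant because it becomes cationic in step 8.

**Step 8**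
Reactants: 13 allylic alcohol (both C3 epimers)
Product: 15 cis-fused bicyclic silyl enol ether (guaiane numbering: 1β-H and 5β-H; CH2Ar β and CH3 α on C4; OTBS on C7 of the C6=C7 bond; exocyclic C10=CH2), via allylic triflate 14 (not isolated)
Conditions: Tf2O (1.1 equiv), 2,6-lutidine (2.5 equiv), CH2Cl2 (0.005 M), −78 °C; then aq. NaHCO3
Reagents that add atoms: trifluoromethanesulfonic anhydride, O=S(=O)(OS(=O)(=O)C(F)(F)F)C(F)(F)F (triflate group of 14 only)
Why: Triflation of the allylic alcohol and ionization at −78 °C should give the 2-(trimethylsilylmethyl)allyl cation C1–C10–C9, which adds across the termini C5 and C8 of the tethered 2-silyloxydiene; the tertiary C10 cation so formed is β to silicon and collapses by loss of Me3Si+ to the exocyclic methylene, while the silyl enol ether remains as the new C6=C7 ring alkene. The closest known reaction type is the intramolecular (4+3) cycloaddition of 2-(trimethylsilylmethyl)allyl cations with tethered 1,3-dienes, which gives 5,7-fused methylenecycloheptenes. The cyclopentane is closed by the C1–C5 bond across the three-atom tether C2–C3–C4 and the cycloheptene by the C8–C9 bond between the two unsubstituted termini, in a concerted or closely stepwise (4+3) mode. The new stereocentres C1 and C5 are controlled by the quaternary C4: the diene arm C6 and the allyl unit C10 should both take the methyl face of the forming cyclopentane, away from the large arylmethyl group, which gives the cis-fused 1β-H,5β-H adduct (C5 is removed later, C1 is kept). The step needs ionization without proton loss or arene alkylation, which the non-nucleophilic base, high dilution and the fully substituted ortho positions of the trimethoxyphenyl ring should secure; the position of the later enone is fixed because the silyloxy group sits on the internal diene carbon C7.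

**Step 9**
Reactants: 15 cis-fused bicyclic silyl enol ether with exocyclic C10=CH2
Product: 16 cis-fused bicyclic silyl enol ether with saturated C10 (1β-H and 5β-H; 10β-H and 10α-CH3; OTBS on C7 of the C6=C7 bond)
Conditions: H2 (1 atm), RhCl(PPh3)3 (5 mol%), benzene, rt
Reagents that add atoms: none
Why: Homogeneous hydrogenation should reduce the 1,1-disubstituted exocyclic alkene and leave the trisubstituted silyl enol ether, with hydrogen delivered to the convex β face of the cis-fused bicycle because the cyclopentane carbon C2 shields the α face next to C10, which sets 10β-H and the 10α-methyl group.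

**Step 10**
Reactants: 16 cis-fused bicyclic silyl enol ether with saturated C10
Product: 17 bicyclic enone (C5=C6–C7=O; 1β-H; 10α-CH3; CH2Ar β and CH3 α on C4)
Conditions: Pd(OAc)2 (1.1 equiv), MeCN, rt
Reagents that add atoms: none
Why: Saegusa–Ito oxidation, in which the palladium enolate formed regiospecifically at C6 should undergo syn β-hydride elimination of the C5 hydrogen, placing the double bond at C5=C6 only; C5 loses its stereocentre while C1, C4 and C10 are untouched.

**Step 11**
Reactants: 17 bicyclic enone; 18 isopropyltriphenylphosphonium iodide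
Product: 19 bicyclic diene (C5=C6 and exocyclic C7=C(CH3)2; 1β-H; 10α-CH3)
Conditions: 18, n-BuLi, THF, 0 °C; then 17, −78 °C to rt
Reagents that add atoms: none
Why: Wittig olefination of the C7 ketone with the non-stabilized isopropylidene ylide (1,2-addition to the enone carbonyl) should give the exocyclic tetrasubstituted alkene and thus the C5=C6–C7=C11 diene; no stereocentre is formed.

**Step 12**
Reactants: 19 bicyclic diene
Product: 20 alkenyl oxirane (spiro-epoxide C7–O–C11 with the oxygen β on C7; C5=C6 retained)
Conditions: mCPBA (1.05 equiv), NaHCO3, CH2Cl2, −20 °C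
Reagents that add atoms: 3-chloroperbenzoic acid, OOC(=O)c1cccc(Cl)c1
Why: Prilezhaev epoxidation should occur at the more electron-rich tetrasubstituted C7=C11 bond rather than at the hindered trisubstituted C5=C6 bond, and from the β face because C9 and C10 lie on the α side of the diene plane (C1 carries 1β-H), which sets the C7–O bond β.

**Step 13**
Reactants: 20 alkenyl oxirane
Product: 21 tertiary alcohol (7α-H and 7β-C(CH3)2OH; C5=C6; 1β-H; 10α-CH3; 2,4,6-trimethoxybenzyl on C4)
Conditions: Pd2(dba)3·CHCl3 (2.5 mol%), n-Bu3P (5 mol%), HCO2H, Et3N, 1,4-dioxane, rt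
Reagents that add atoms: none
Why: Palladium-catalysed formate hydrogenolysis of an alkenyl oxirane (Tsuji–Trost-type ionization), in which zerovalent palladium opens the allylic C7–O bond with inversion and the formate-derived hydride is delivered from the metal to C7 (C5 being blocked by the quaternary C4), so the net inversion should give 7α-H and the 7β-hydroxyisopropyl group with the alkene kept at C5=C6.

**Step 14**
Reactants: 21 tertiary alcohol
Product: 23 aryl aldehyde (21 with CHO on one of the two free ring positions), via aryllithium 22 (not isolated)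
Conditions: n-BuLi (2.3 equiv), TMEDA, THF, 0 °C; DMF, −78 to 0 °C; aq. NH4Cl
Reagents that add atoms: n-butyllithium, [Li]CCCC (lithium of 22 only); N,N-dimethylformamide, CN(C)C=O
Why: Directed ortho-metalation, in which n-BuLi first deprotonates the tertiary alcohol and then lithiates one of the two equivalent ring positions flanked by two methoxy groups (far more acidic than any allylic C–H), and DMF formylates the aryllithium; no stereocentre is affected.

**Step 15**
Reactants: 23 aryl aldehyde; 24 3-methylbutanoic anhydride
Product: 26 tri-O-methyl ether of the target (arene bearing CHO and 3-methylbutanoyl), via lithiated amino alkoxide 25 (not isolated)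
Conditions: LiN(CH3)CH2CH2N(CH3)2 (from the amine and n-BuLi, 2.2 equiv), THF, −20 °C; n-BuLi (1.3 equiv), −20 to 0 °C; 24 (1.1 equiv), −78 °C; aq. citric acid
Reagents that add atoms: lithium [2-(dimethylamino)ethyl](methyl)amide, [Li]N(C)CCN(C)C (in 25 only); n-butyllithium, [Li]CCCC (lithium of 25 only)
Why: Directed ortho-metalation with in-situ protection, in which the lithium amide adds to the aldehyde to give an α-amino alkoxide that survives n-BuLi, the last ring position (again between two methoxy groups) is lithiated and acylated by the anhydride at low temperature (the di-ortho-substituted aryl ketone resists a second addition), and aqueous acid returns the aldehyde.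

**Step 16**
Reactants: 26 tri-O-methyl ether of the target
Product: 27 target compound
Conditions: NaSEt (12 equiv), DMF, 120 °C; then 1 M HCl
Reagents that add atoms: none
Why: Nucleophilic cleavage of aryl methyl ethers by ethanethiolate (SN2 at the methyl carbon) is fast for methoxy groups ortho to a carbonyl, which all three are, and the non-acidic conditions should spare the tertiary alcohol, the trisubstituted alkene and the four stereocentres.

**Compound list**
1 | 2-iodo-1,3,5-trimethoxybenzene | COc1cc(OC)c(I)c(OC)c1 | starting material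
2 | 2-methylprop-2-en-1-ol | CC(=C)CO | starting material
3 | rac-2-methyl-3-(2,4,6-trimethoxyphenyl)propanal | COc1cc(OC)c(CC(C)C=O)c(OC)c1 | intermediate
4 | prop-2-en-1-ol | C=CCO | starting material
5 | (R)-2-methyl-2-[(2,4,6-trimethoxyphenyl)methyl]pent-4-enal | COc1cc(OC)c(C[C@@](C=O)(C)CC=C)c(OC)c1 | intermediate
6 | dimethyl (2-oxopropyl)phosphonate | COP(=O)(CC(C)=O)OC | starting material
7 | (R,E)-5-methyl-5-[(2,4,6-trimethoxyphenyl)methyl]octa-3,7-dien-2-one | COc1cc(OC)c(C[C@@](/C=C/C(C)=O)(C)CC=C)c(OC)c1 | intermediate
8 | tert-butyl(dimethyl){[(3E,5R)-5-methyl-5-[(2,4,6-trimethoxyphenyl)methyl]octa-1,3,7-trien-2-yl]oxy}silane | COc1cc(OC)c(C[C@@](/C=C/C(=C)O[Si](C)(C)C(C)(C)C)(C)CC=C)c(OC)c1 | intermediate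
9 | 2-[(4R,5E)-7-(tert-butyldimethylsilyloxy)-4-methyl-4-[(2,4,6-trimethoxyphenyl)methyl]octa-5,7-dien-1-yl]-4,4,5,5-tetramethyl-1,3,2-dioxaborolane (not isolated) | COc1cc(OC)c(C[C@@](/C=C/C(=C)O[Si](C)(C)C(C)(C)C)(C)CCCB2OC(C)(C)C(C)(C)O2)c(OC)c1 | intermediate
10 | (4R,5E)-7-(tert-butyldimethylsilyloxy)-4-methyl-4-[(2,4,6-trimethoxyphenyl)methyl]octa-5,7-dien-1-ol | COc1cc(OC)c(C[C@@](/C=C/C(=C)O[Si](C)(C)C(C)(C)C)(C)CCCO)c(OC)c1 | intermediate
11 | (4R,5E)-7-(tert-butyldimethylsilyloxy)-4-methyl-4-[(2,4,6-trimethoxyphenyl)methyl]octa-5,7-dienal | COc1cc(OC)c(C[C@@](/C=C/C(=C)O[Si](C)(C)C(C)(C)C)(C)CCC=O)c(OC)c1 | intermediate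
12 | (2-bromoallyl)trimethylsilane | C=C(Br)C[Si](C)(C)C | starting material
13 | (6R,7E)-9-(tert-butyldimethylsilyloxy)-6-methyl-2-methylidene-1-(trimethylsilyl)-6-[(2,4,6-trimethoxyphenyl)methyl]deca-7,9-dien-3-ol (both C3 epimers) | COc1cc(OC)c(C[C@@](/C=C/C(=C)O[Si](C)(C)C(C)(C)C)(C)CCC(O)C(=C)C[Si](C)(C)C)c(OC)c1 | intermediate
14 | trifluoromethanesulfonate of 13 (allylic triflate, not isolated) | COc1cc(OC)c(C[C@@](/C=C/C(=C)O[Si](C)(C)C(C)(C)C)(C)CCC(OS(=O)(=O)C(F)(F)F)C(=C)C[Si](C)(C)C)c(OC)c1 | intermediate
15 | cis-fused bicyclo[5.3.0]decadiene (1β-H and 5β-H; CH2Ar β and CH3 α on C4; C6=C7 silyl enol ether with OTBS on C7; exocyclic C10=CH2) | COc1cc(OC)c(C[C@@]2(C)CC[C@H]3[C@@H]2C=C(O[Si](C)(C)C(C)(C)C)CCC3=C)c(OC)c1 | intermediate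
16 | as 15 with saturated C10 (10β-H and 10α-CH3) | COc1cc(OC)c(C[C@@]2(C)CC[C@H]3[C@@H]2C=C(O[Si](C)(C)C(C)(C)C)CC[C@H]3C)c(OC)c1 | intermediate
17 | bicyclic enone (C5=C6–C7=O; 1β-H; 10α-CH3; CH2Ar β and CH3 α on C4) | COc1cc(OC)c(C[C@@]2(C)CC[C@H]3C2=CC(=O)CC[C@H]3C)c(OC)c1 | intermediate
18 | isopropyltriphenylphosphonium iodide | CC(C)[P+](c1ccccc1)(c1ccccc1)c1ccccc1.[I-] | starting material
19 | bicyclic diene (C5=C6 and exocyclic C7=C(CH3)2) | COc1cc(OC)c(C[C@@]2(C)CC[C@H]3C2=CC(=C(C)C)CC[C@H]3C)c(OC)c1 | intermediate
20 | alkenyl oxirane (spiro-epoxide C7–O–C11; oxygen β on C7) | COc1cc(OC)c(C[C@@]2(C)CC[C@H]3C2=C[C@]4(OC4(C)C)CC[C@H]3C)c(OC)c1 | intermediate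
21 | tertiary alcohol (7α-H; 7β-C(CH3)2OH; C5=C6; 1β-H; 10α-CH3; 2,4,6-trimethoxybenzyl β on C4) | COc1cc(OC)c(C[C@@]2(C)CC[C@H]3C2=C[C@H](C(C)(C)O)CC[C@H]3C)c(OC)c1 | intermediate
22 | dilithio species of 21 (lithium alkoxide and 3-lithioarene, not isolated) | [Li]c1c(OC)cc(OC)c(C[C@@]2(C)CC[C@H]3C2=C[C@H](C(C)(C)O[Li])CC[C@H]3C)c1OC | intermediate
23 | aryl aldehyde (3-formyl derivative of 21) | O=Cc1c(OC)cc(OC)c(C[C@@]2(C)CC[C@H]3C2=C[C@H](C(C)(C)O)CC[C@H]3C)c1OC | intermediate
24 | 3-methylbutanoic anhydride | CC(C)CC(=O)OC(=O)CC(C)C | starting material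
25 | lithiated α-amino alkoxide of 23 (aryllithium with protected aldehyde, not isolated) | [Li]c1c(OC)c(C(O[Li])N(C)CCN(C)C)c(OC)c(C[C@@]2(C)CC[C@H]3C2=C[C@H](C(C)(C)O[Li])CC[C@H]3C)c1OC | intermediate
26 | tri-O-methyl ether of the target (3-formyl-5-(3-methylbutanoyl)-2,4,6-trimethoxybenzyl on C4) | CC(C)CC(=O)c1c(OC)c(C=O)c(OC)c(C[C@@]2(C)CC[C@H]3C2=C[C@H](C(C)(C)O)CC[C@H]3C)c1OC | intermediate
27 | target: 2,4,6-trihydroxy-3-(3-methylbutanoyl)-5-(guai-5-en-11-ol-4-ylmethyl)benzaldehyde (1β-H; 4β-CH2Ar; 7β-C(CH3)2OH; 10α-CH3) | CC(C)CC(=O)c1c(O)c(C=O)c(O)c(C[C@@]2(C)CC[C@H]3C2=C[C@H](C(C)(C)O)CC[C@H]3C)c1O | target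

**Totals**
Total step count: 16. Longest linear sequence: 16 steps (from 1; compounds 2, 4, 6, 12, 18 and 24 are commercial inputs).

**The three steps most likely to fail**

Step 8 (key step). The cation may be lost by proton loss to a diene, or may form only one C–C bond by open-chain capture at the silyl enol ether. The ring fusion may also form without the expected preference for the cis adduct on the methyl face of C4. The fallback sets out from aldehyde 11. A Wittig reaction with cyclopropylidenetriphenylphosphorane (from cyclopropyltriphenylphosphonium bromide and NaH, THF, 60 °C) should give the alkylidenecyclopropane F1. A palladium-catalysed intramolecular (4+3) cycloaddition of the alkylidenecyclopropane with the silyloxydiene (Pd2(dba)3, P(O-i-Pr)3, dioxane, 100 °C), a neutral and non-cationic mode of ring closure that also delivers the exocyclic methylene at C10, should then give 15, where the route is rejoined.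

Step 11. The ylide may act as a base rather than a nucleophile: deprotonation at C1 (γ position of the enone) or at C8 would lead to enolization, deconjugation and loss of the C1 configuration in place of olefination. The fallback sets out from enone 17 and uses a Julia olefination. CeCl3-mediated 1,2-addition of 2-lithio-2-(phenylsulfonyl)propane (from isopropyl phenyl sulfone and n-BuLi, THF, −78 °C) should give the β-hydroxy sulfone F2. Reductive elimination with SmI2 and HMPA in THF should then give diene 19, where the route is rejoined.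

Step 2. Enantiofacial discrimination may be insufficient in the formation of the quaternary carbon, because the two α-substituents of the enamine (CH3 and CH2Ar) are both saturated carbon groups of moderate size difference. The fallback sets out from aldehyde 3. O-Acylation of its potassium enolate (KOt-Bu, THF, −78 °C) with allyl chloroformate should give the allyl enol carbonate F3. A decarboxylative asymmetric allylic alkylation (Pd2(dba)3·CHCl3 with a chiral C2-symmetric bis(2-diphenylphosphinobenzamide) ligand, dioxane, rt), in which the enolate and the π-allyl cation are formed as an ion pair inside the chiral pocket, should then give 5, where the route is rejoined.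

**Further compounds**
F1 | step 8 | alkylidenecyclopropane: tert-butyl{[(3E,5R)-8-cyclopropylidene-5-methyl-5-[(2,4,6-trimethoxyphenyl)methyl]octa-1,3-dien-2-yl]oxy}dimethylsilane | COc1cc(OC)c(C[C@@](/C=C/C(=C)O[Si](C)(C)C(C)(C)C)(C)CCC=C2CC2)c(OC)c1
F2 | step 11 | β-hydroxy sulfone: adduct of 17 with a hydroxyl group and a 2-(phenylsulfonyl)propan-2-yl group on C7 (both C7 epimers) | COc1cc(OC)c(C[C@@]2(C)CC[C@H]3C2=CC(O)(C(C)(C)S(=O)(=O)c4ccccc4)CC[C@H]3C)c(OC)c1
F3 | step 2 | allyl enol carbonate: allyl (E)-2-methyl-3-(2,4,6-trimethoxyphenyl)prop-1-en-1-yl carbonate | COc1cc(OC)c(C/C(C)=C/OC(=O)OCC=C)c(OC)c1
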